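**Assumption:** the target has no stereocentre and its 20-membered ring is taken to be conformationally mobile, so no stereocontrol is needed; compound 14 is made and used as the racemate.

Atom labels: ring A has O-aryl on A1, OH on A3 and the chain on A5. Ring B has O-aryl on B1, OH on B2 and B4, and the chain on B6. The chain runs from C1' (on B6) to C14' (on A5).

## Analysis of the target

Target 20 is a 20-membered cyclophane in which two benzene rings are joined twice: through the A1–O–B1 diaryl ether and through an unbranched chain of fourteen methylene groups from B6 to A5. Ring A is a 1,3,5-trisubstituted arene. Ring B is tetrasubstituted: the ether oxygen on B1 lies between a hydroxyl on B2 and the chain on B6, and a second hydroxyl sits on B4, para to B1. There is no stereocentre, so nothing has to be set or preserved. The sensitive parts are the three free phenols and above all ring B, a hydroquinone mono-aryl ether that is easily oxidised towards a quinone, so the phenols should stay masked until the last step. The synthesis is hard for two reasons: electrophilic substitution of a resorcinol or hydroquinone does not give the oxygen pattern of ring B with the chain in the right place, and the large ring has to be closed through an oxygen that has a substituent on each side. The plan rests on one observation: B1–B2–B3–B4 is a four-carbon unit with oxygen on B1, B2 and B4 and hydrogen on B3, which is the pattern of a 3-alkoxycyclobutene-1,2-dione, while B6 (with the chain) and B5 (CH) are the two carbons of a 1,1-disubstituted alkene. Ring B can therefore be grown from a squaric acid derivative and a chain-bearing alkene by electrocyclic ring expansion, with every substituent fixed by connectivity.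

## Retrosynthetic reasoning

**20 to 19.** The three O–alkyl bonds (methyl on the A3 and B4 oxygens, isopropyl on the B2 oxygen) are cut first, leading back to the tri-ether 19. All three are alkyl aryl ethers that one Lewis-acid dealkylation removes together, whereas the diaryl ether has no alkyl carbon and stays. This keeps the oxidisable free phenols out of every earlier step.

**19 to 18.** The A1–O bond is cut, opening the macrocycle to the seco compound 18, with a chloride on A1 and a free hydroxyl on B1. This bond is chosen over a chain C–C bond because the ring expansion delivers B1 as a hydroxyl, and because a chloride on ring A survives all the organometallic chemistry that builds the chain. The forward reaction has to join a hindered phenol to an unactivated chloroarene at high dilution, which calls for palladium with a bulky phosphine.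

**18 to 17.** The methyl–oxygen bond on B4 is cut, giving hydroquinone 17. The forward step must tell the two hydroxyls apart; B4 is open on both sides and B1 is flanked on both sides, so a single equivalent of alkylating agent should suffice.

**17 to 14.** Ring B is taken apart at the B4–B5 bond, and B1–B4 is folded back into a four-membered ring, giving the 4-alkenyl-4-hydroxycyclobutenone 14. This is where the route earns its economy: one thermal step forms the ring, places three oxygens and the chain, and leaves B1 and B4 as hydroxyls of different steric character. The forward reaction needs the alkenyl group to turn towards the ketene during ring opening.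

**14 to 12 and 9.** The bond between the carbinol carbon and the alkenyl carbon is cut, giving the semisquarate 12 and the alkenyllithium 13, which comes from the vinyl bromide 9 by halogen–lithium exchange. Addition has to occur at the carbonyl of 12 that is not part of the vinylogous ester; that carbonyl is the more electrophilic one.

**12 to 10.** Dione 12 is traced to commercial diisopropyl squarate 10 through the hydroxycyclobutenone 11: one carbonyl is reduced and the resulting allylic alcohol is transposed under acid with loss of one isopropoxy group.

**9 to 6 and 7.** The C1'–C2' bond is cut. The Grignard reagent 8, made from the bromide 6, would displace the allylic bromide of 2,3-dibromopropene 7; both modes of allylic substitution give the same 2-bromoalkene, so regiochemistry is not an issue.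

**6 to 3 and 1.** The C13'–C14' bond is cut as an alkene. Wittig reaction of aldehyde 3 with ylide 4 gives 5, and hydrogenation gives 6. Ylide 4 comes from phosphonium salt 2, and 2 from 1,12-dibromododecane 1, which supplies C2' to C13' and keeps a bromide at the far end for the Grignard step.

## Alternatives that were turned down

**Alternative 1: ring contraction by sulfone extrusion.** The chain is cut at C1'=C2', next to ring B. A 21-membered benzylic sulfone A2, closed beforehand by sulfide alkylation and oxidised, would be α-halogenated in situ under basic conditions and undergo Ramberg–Bäcklund 1,3-elimination. Loss of SO2 from the episulfone forms the C1'=C2' bond and contracts the ring to the 20-membered (E)-alkene A1, which would then be hydrogenated and demethylated.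
- For it: closing the large ring by sulfur alkylation is very dependable, and the diaryl ether can be made earlier between two separate arenes, where a hindered coupling is easier to force. On the reliability of the macrocyclisation this alternative is stronger than the chosen route.
- Against it: it does nothing for the real problem of ring B. The 1,2,4-trioxygenated ring with a benzylic carbon on B6 would still have to be made by stepwise aromatic substitution. Sulfur is introduced, oxidised and expelled, and an alkene is made only to be reduced, so the step count is clearly higher. The electron-rich rings also have to withstand the basic halogenating medium.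
- In comparison, the chosen route accepts a riskier ring closure in exchange for building ring B in a single step, with its pattern fixed by connectivity.

**Alternative 2: aryne insertion for the crowded edge of ring B.** The B6–C1' bond and a B1–carbon bond are made on an existing arene. A dimethoxy-substituted aryne, released by fluoride from an ortho-silyl aryl triflate, would insert into the C–C bond between the ketone carbonyl and the α-carbon of a β-keto ester. The product is the acyl-alkylation product A3, methyl 2-(2-acetyl-3,5-dimethoxyphenyl)acetate, in which the acetyl group stands in for the B1 oxygen.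
- For it: the regiochemistry is well understood (the methoxy group next to the triple bond sends the carbon nucleophile to the far aryne carbon), the conditions are mild, and no strong base or heat-sensitive four-membered ring is involved. On mildness and predictability of the key step it is at least as good as the chosen route.
- Against it: the step closes no ring. The B1 oxygen appears only after a Baeyer–Villiger oxidation and hydrolysis. A3 carries only C1' and C2', so twelve chain carbons and ring A must still be attached. The aryne precursor itself takes several steps, and the macrocyclisation is left unsolved.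
- In comparison, the chosen route delivers B1 as a free hydroxyl directly, with the full chain and ring A already in place.

**Alternative 3: two-directional biomimetic folding.** Both rings are cut at once, at the A4–A5 and B5–B6 bonds. An open-chain bis(diketo-dioxinone) A5 would undergo a base-induced double aldol condensation and dehydration. This gives the bis-resorcylate A4, 5,5'-(tetradecane-1,14-diyl)bis(7-hydroxy-2,2-dimethyl-4H-benzo[d][1,3]dioxin-4-one), whose masked carboxyls are removed later.
- For it: two arenes and the whole carbon skeleton arise in one operation from acyclic material, and the 5-alkylresorcinol pattern of ring A comes out exactly right. In step economy up to the bis-arene stage it is stronger than the chosen route.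
- Against it: A4 is symmetric, and the target is not. Polyketide folding gives only 1,3-dioxygenation, so the B1 oxygen is missing. It would have to be created by oxidative C–O coupling of the ring A phenol onto a C–H position of ring B, which requires desymmetrising two identical rings and four similar phenols and competes with C–C coupling and over-oxidation.
- In comparison, the chosen route makes the two rings different from the start, places the B1 oxygen by the rearrangement, and closes the ether between defined partners (A1–Cl and B1–OH).

Key step: step 8

## Route

Step 1
Reactants: 1 1,12-dibromododecane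
Product: 2 (12-bromododecyl)triphenylphosphonium bromide
Conditions: PPh3 (1 equiv), 1 (3 equiv), toluene, 110 °C; salt collected, excess 1 washed out with hexane
Reagents that add atoms: triphenylphosphine, c1ccc(cc1)P(c1ccccc1)c1ccccc1
Why: SN2 quaternisation of the phosphine by a primary bromide; the excess of 1 and the separation of the mono-salt from toluene should keep the second bromide untouched.

Step 2
Reactants: 2 (12-bromododecyl)triphenylphosphonium bromide; 3 3-chloro-5-methoxybenzaldehyde
Product: 5 1-[(1Z)-13-bromotridec-1-en-1-yl]-3-chloro-5-methoxybenzene (Z expected to predominate; the E isomer is equally usable), via (12-bromododecylidene)triphenylphosphorane 4 (not isolated)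
Conditions: NaN(SiMe3)2, THF, −78 °C; then 3, −78 °C → rt
Reagents that add atoms: none
Why: Wittig olefination; the non-stabilised ylide 4 is formed cold and trapped at once by the non-enolisable aldehyde, which should keep the remote bromide from alkylating it, and the alkene geometry is irrelevant because the double bond is reduced in step 3.

Step 3
Reactants: 5 1-[(1Z)-13-bromotridec-1-en-1-yl]-3-chloro-5-methoxybenzene
Product: 6 1-(13-bromotridecyl)-3-chloro-5-methoxybenzene
Conditions: H2 (1 atm), RhCl(PPh3)3 (5 mol %), toluene–EtOH, rt
Reagents that add atoms: none
Why: Homogeneous hydrogenation with Wilkinson's catalyst RhCl(PPh3)3 saturates the disubstituted alkene and should leave the aryl chloride and the primary bromide alone, which a heterogeneous palladium catalyst would not guarantee.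

Step 4
Reactants: 6 1-(13-bromotridecyl)-3-chloro-5-methoxybenzene; 7 2,3-dibromoprop-1-ene
Product: 9 1-(15-bromohexadec-15-en-1-yl)-3-chloro-5-methoxybenzene, via alkylmagnesium bromide 8 (not isolated)
Conditions: Mg (I2-activated), THF, 45 °C; then added to 7 (1.5 equiv), CuI (5 mol %), THF, −10 °C → rt
Reagents that add atoms: none
Why: Magnesium inserts into the primary C–Br bond while the aryl chloride is inert under these conditions; copper-catalysed allylic substitution of a Grignard reagent on 2,3-dibromopropene is the standard route to 2-bromoalk-1-enes, and SN2 and SN2' attack give the same product.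

Step 5
Reactants: 10 diisopropyl squarate (3,4-diisopropoxycyclobut-3-ene-1,2-dione)
Product: 11 4-hydroxy-2,3-diisopropoxycyclobut-2-en-1-one (racemic)
Conditions: LiAlH(OtBu)3 (1.1 equiv), THF, 0 °C; aqueous work-up
Reagents that add atoms: none
Why: The bulky hydride reduces one of the two equivalent carbonyl groups and should stop at the hydroxycyclobutenone (selective 1,2-reduction of a squarate); the new stereocentre forms as a racemate and is lost in step 6.

Step 6
Reactants: 11 4-hydroxy-2,3-diisopropoxycyclobut-2-en-1-one
Product: 12 3-isopropoxycyclobut-3-ene-1,2-dione
Conditions: conc. aq. HCl (cat.), CH2Cl2, rt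
Reagents that add atoms: water, O
Why: Acid ionises the allylic C4 hydroxyl to an alkoxy-stabilised cyclobutenyl cation, water adds at C2 and the hemiketal collapses with loss of propan-2-ol; this acid-promoted allylic transposition after squarate reduction is the established entry to 3-alkoxycyclobutenediones.

Step 7
Reactants: 9 1-(15-bromohexadec-15-en-1-yl)-3-chloro-5-methoxybenzene; 12 3-isopropoxycyclobut-3-ene-1,2-dione
Product: 14 4-[16-(3-chloro-5-methoxyphenyl)hexadec-1-en-2-yl]-4-hydroxy-3-isopropoxycyclobut-2-en-1-one (racemic), via alkenyllithium 13 (not isolated)
Conditions: tert-butyllithium (2.0 equiv), Et2O, −78 °C; then 12, THF, −78 °C; NH4Cl (aq), −78 °C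
Reagents that add atoms: none
Why: Bromine–lithium exchange at −78 °C is far faster than any reaction at the aryl chloride; the alkenyllithium 13 should then add 1,2 to the C2 carbonyl of 12, the ketone-like one, because the C1 carbonyl is deactivated as part of the vinylogous ester O=C–C=C–O; the carbinol centre forms as a racemate and disappears in step 8.

Step 8
Reactants: 14 4-[16-(3-chloro-5-methoxyphenyl)hexadec-1-en-2-yl]-4-hydroxy-3-isopropoxycyclobut-2-en-1-one
Product: 17 2-[14-(3-chloro-5-methoxyphenyl)tetradecyl]-6-isopropoxybenzene-1,4-diol, via dienylketene 15 (not isolated), via cyclohexadienone 16 (not isolated)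
Conditions: p-xylene (degassed, 0.01 M), 138 °C, argon
Reagents that add atoms: none
Why: Heating should open the cyclobutenone by a thermal conrotatory four-electron electrocyclic cleavage of the C1–C4 bond, in which the C4 hydroxyl turns outward for electronic reasons and the alkenyl group therefore turns inward, giving the (Z)-dienylketene 15. The ketene carbon and the terminal methylene of the 1,1-disubstituted alkene are then within bonding distance, and a thermal disrotatory six-electron electrocyclisation should form the B4–B5 bond and close ring B as the six-membered cyclohexadienone 16. Enolisation of the CH2–C=O unit of 16 is driven by aromatisation and should deliver hydroquinone 17. This is the Moore rearrangement of 4-alkenyl-4-hydroxycyclobutenones, the closest known reaction type, applied here to a 3-alkoxy-2-unsubstituted ring. No stereocentre is formed, and the carbinol centre of racemic 14 becomes the planar carbon B1. The selectivity needed is outward over inward rotation of the hydroxyl, since an inward hydroxyl would add to the ketene and give a 2(5H)-furanone; the oxygen lone pairs secure the outward mode. The substitution pattern follows from connectivity alone: C4 becomes B1 between the isopropoxy carbon B2 and the chain carbon B6, and the former carbonyl carbon becomes B4. High dilution and exclusion of oxygen are meant to suppress ketene oligomerisation and quinone formation.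

Step 9
Reactants: 17 2-[14-(3-chloro-5-methoxyphenyl)tetradecyl]-6-isopropoxybenzene-1,4-diol
Product: 18 2-[14-(3-chloro-5-methoxyphenyl)tetradecyl]-6-isopropoxy-4-methoxyphenol
Conditions: MeI (1.05 equiv), K2CO3, acetone (degassed), rt, argon
Reagents that add atoms: iodomethane, CI
Why: Williamson etherification under weak base; the B4 hydroxyl, with hydrogen on both sides, should be both the more acidic and the more accessible one, while the B1 hydroxyl sits between the isopropoxy group and the chain, so one equivalent of iodomethane should react at B4, as in the mono-alkylation of other 2,6-disubstituted hydroquinones.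

Step 10
Reactants: 18 2-[14-(3-chloro-5-methoxyphenyl)tetradecyl]-6-isopropoxy-4-methoxyphenol
Product: 19 macrocyclic tri-ether: 20-membered ring closed by the A1–O–B1 diaryl ether, with methoxy on A3, isopropoxy on B2, methoxy on B4 and the fourteen-carbon chain from B6 to A5
Conditions: Pd(OAc)2 (10 mol %), 2-di-tert-butylphosphino-2',4',6'-triisopropylbiphenyl (15 mol %), K3PO4, toluene, 100 °C, syringe-pump addition of 18 to a final 0.002 M
Reagents that add atoms: none
Why: Proposed new method: zerovalent palladium carrying the bulky biaryl phosphine should insert into the A1–Cl bond, the tethered B1 phenoxide should replace chloride on divalent palladium, and C–O reductive elimination from the aryl(aryloxy)palladium species should close the 20-membered ring; the closest known reactions are the intermolecular palladium-catalysed etherification of unactivated aryl chlorides with ortho-substituted phenols using this ligand class and the copper-mediated Ullmann macrocyclisation of halide–phenol seco compounds to diaryl ether macrocycles.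

Step 11
Reactants: 19 macrocyclic tri-ether (methoxy on A3 and B4, isopropoxy on B2)
Product: 20 target macrocycle: ring A with O-aryl on A1 and OH on A3; ring B with O-aryl on B1 and OH on B2 and B4; (CH2)14 chain from B6 to A5
Conditions: BBr3 (8 equiv), CH2Cl2, −78 °C → rt; then MeOH, H2O
Reagents that add atoms: none
Why: BBr3 cleaves alkyl aryl ethers by O–B coordination and bromide attack at the alkyl carbon, the secondary isopropyl group fastest; the diaryl ether offers no alkyl carbon and should survive, and aqueous work-up hydrolyses the aryl borates to the three phenols.

## Compound list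

1 | 1,12-dibromododecane | BrCCCCCCCCCCCCBr | starting material
2 | (12-bromododecyl)triphenylphosphonium bromide | [Br-].BrCCCCCCCCCCCC[P+](c1ccccc1)(c1ccccc1)c1ccccc1 | intermediate
3 | 3-chloro-5-methoxybenzaldehyde | COc1cc(Cl)cc(C=O)c1 | starting material
4 | (12-bromododecylidene)triphenylphosphorane | BrCCCCCCCCCCCC=P(c1ccccc1)(c1ccccc1)c1ccccc1 | intermediate (not isolated)
5 | 1-[(1Z)-13-bromotridec-1-en-1-yl]-3-chloro-5-methoxybenzene (Z isomer shown) | COc1cc(Cl)cc(/C=C\CCCCCCCCCCCBr)c1 | intermediate
6 | 1-(13-bromotridecyl)-3-chloro-5-methoxybenzene | COc1cc(Cl)cc(CCCCCCCCCCCCCBr)c1 | intermediate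
7 | 2,3-dibromoprop-1-ene | C=C(Br)CBr | starting material
8 | [13-(3-chloro-5-methoxyphenyl)tridecyl]magnesium bromide | COc1cc(Cl)cc(CCCCCCCCCCCCC[Mg]Br)c1 | intermediate (not isolated)
9 | 1-(15-bromohexadec-15-en-1-yl)-3-chloro-5-methoxybenzene | COc1cc(Cl)cc(CCCCCCCCCCCCCCC(Br)=C)c1 | intermediate
10 | diisopropyl squarate (3,4-diisopropoxycyclobut-3-ene-1,2-dione) | CC(C)OC1=C(OC(C)C)C(=O)C1=O | starting material
11 | 4-hydroxy-2,3-diisopropoxycyclobut-2-en-1-one (racemic) | CC(C)OC1=C(OC(C)C)C(O)C1=O | intermediate
12 | 3-isopropoxycyclobut-3-ene-1,2-dione | CC(C)OC1=CC(=O)C1=O | intermediate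
13 | [16-(3-chloro-5-methoxyphenyl)hexadec-1-en-2-yl]lithium | [Li]C(=C)CCCCCCCCCCCCCCc1cc(Cl)cc(OC)c1 | intermediate (not isolated)
14 | 4-[16-(3-chloro-5-methoxyphenyl)hexadec-1-en-2-yl]-4-hydroxy-3-isopropoxycyclobut-2-en-1-one (racemic) | O=C1C=C(OC(C)C)C1(O)C(=C)CCCCCCCCCCCCCCc1cc(Cl)cc(OC)c1 | intermediate
15 | (3Z)-5-[14-(3-chloro-5-methoxyphenyl)tetradecyl]-4-hydroxy-3-isopropoxyhexa-1,3,5-trien-1-one | O=C=C/C(OC(C)C)=C(\C(=C)CCCCCCCCCCCCCCc1cc(Cl)cc(OC)c1)O | intermediate (not isolated)
16 | 5-[14-(3-chloro-5-methoxyphenyl)tetradecyl]-4-hydroxy-3-isopropoxycyclohexa-2,4-dien-1-one | O=C1CC(CCCCCCCCCCCCCCc2cc(Cl)cc(OC)c2)=C(O)C(OC(C)C)=C1 | intermediate (not isolated)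
17 | 2-[14-(3-chloro-5-methoxyphenyl)tetradecyl]-6-isopropoxybenzene-1,4-diol | Oc1c(OC(C)C)cc(O)cc1CCCCCCCCCCCCCCc1cc(Cl)cc(OC)c1 | intermediate
18 | 2-[14-(3-chloro-5-methoxyphenyl)tetradecyl]-6-isopropoxy-4-methoxyphenol | Oc1c(OC(C)C)cc(OC)cc1CCCCCCCCCCCCCCc1cc(Cl)cc(OC)c1 | intermediate
19 | macrocyclic tri-ether: 20-membered A1–O–B1 diaryl ether cyclophane (a 2-oxa-1(1,3),3(1,2)-dibenzenacycloheptadecaphane) with OMe on A3, O-iPr on B2 and OMe on B4 | COc1cc2cc(c1)Oc1c(OC(C)C)cc(OC)cc1CCCCCCCCCCCCCC2 | intermediate
20 | target: the same 20-membered cyclophane with OH on A3, B2 and B4 | Oc1cc2cc(c1)Oc1c(O)cc(O)cc1CCCCCCCCCCCCCC2 | target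

## Step count and least certain steps

Total step count: 11. Longest linear sequence: 9 steps (steps 1, 2, 3, 4, 7, 8, 9, 10, 11); the squarate branch (steps 5 and 6) joins at step 7.

**Step 10 (carries the label).**
- What may go wrong: closure of a 20-membered ring through a phenoxide with two ortho substituents is slow, so intermolecular etherification to oligomers can win. Oxidative addition of the electron-rich chloroarene at low concentration may lag behind catalyst decay, and hydrodechlorination may erode material.
- Fallback, from 18 back to 19: the chloride would be exchanged for boron by palladium-catalysed borylation with tetrahydroxydiboron (Pd(OAc)2, 2-dicyclohexylphosphino-2',4',6'-triisopropylbiphenyl, KOAc, EtOH, 80 °C), giving {3-[14-(2-hydroxy-3-isopropoxy-5-methoxyphenyl)tetradecyl]-5-methoxyphenyl}boronic acid F1. F1 would then be cyclised by the known copper-promoted oxidative aryl ether macrocyclisation of arylboronic acids with phenols (Chan–Lam–Evans; Cu(OAc)2, pyridine, 4 Å molecular sieves, CH2Cl2, dry air, rt, high dilution) to 19.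

**Step 8 (key step).**
- What may go wrong: a share of inward rotation of the free hydroxyl would lead to lactonisation onto the ketene; the unsubstituted ketene terminus may oligomerise; and the hydroquinone may be oxidised by air during isolation.
- Fallback, from 14 back to 17: the carbinol would be capped first (Me3SiCl, Et3N, 4-dimethylaminopyridine, CH2Cl2, 0 °C) to give 4-[16-(3-chloro-5-methoxyphenyl)hexadec-1-en-2-yl]-3-isopropoxy-4-(trimethylsilyloxy)cyclobut-2-en-1-one F2. Its silyloxy group still rotates outward but cannot add to the ketene. Thermolysis in p-xylene should give 3-[14-(3-chloro-5-methoxyphenyl)tetradecyl]-5-isopropoxy-4-(trimethylsilyloxy)phenol F3, a less oxidisable mono-protected hydroquinone, which would be desilylated with dilute HCl in THF just before use to give 17.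

**Step 9.**
- What may go wrong: a second alkylation at the B1 hydroxyl, some alkylation at the wrong oxygen, or oxidation of the hydroquinone anion to the quinone by traces of air.
- Fallback, from 14 back to 18: the two oxygens would be told apart by connectivity, not by sterics. The carbinol of 14 would be protected with chloromethyl methyl ether (iPr2NEt, CH2Cl2) as 4-[16-(3-chloro-5-methoxyphenyl)hexadec-1-en-2-yl]-3-isopropoxy-4-(methoxymethoxy)cyclobut-2-en-1-one F4. Ring expansion in p-xylene should then give 3-[14-(3-chloro-5-methoxyphenyl)tetradecyl]-5-isopropoxy-4-(methoxymethoxy)phenol F5, in which only the B4 hydroxyl is free. Methylation (MeI, K2CO3, acetone) would give 1-chloro-3-{14-[3-isopropoxy-5-methoxy-2-(methoxymethoxy)phenyl]tetradecyl}-5-methoxybenzene F6, and HCl in MeOH would remove the acetal to give 18.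

**Step 7.**
- What may go wrong: proton abstraction at A2, between chlorine and methoxy, by the alkyllithium, followed by loss of LiCl to an aryne; addition to the vinylogous-ester carbonyl or conjugate addition at C4 of 12; base-induced decomposition of 12.
- Fallback, from 9 back to 14: no alkyllithium would be used. Direct insertion of magnesium into the vinyl bromide (Mg, LiCl, THF, 50 °C) would give [16-(3-chloro-5-methoxyphenyl)hexadec-1-en-2-yl]magnesium bromide F7, which would be added to 12 at −78 °C and quenched with NH4Cl to give 14.

**Step 2.**
- What may go wrong: alkylation of the ylide by the remote bromide of another molecule, and contamination of 2 by the bis-phosphonium salt from step 1.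
- Fallback, from 3 back to 6: the chain terminus would be carried as an alcohol. Commercial 12-bromododecan-1-ol and PPh3 would give (12-hydroxydodecyl)triphenylphosphonium bromide F8. Its ylide-alkoxide (2 equiv NaN(SiMe3)2, THF) would react with 3 to give (12Z)-13-(3-chloro-5-methoxyphenyl)tridec-12-en-1-ol F9. Hydrogenation (H2, RhCl(PPh3)3) would give 13-(3-chloro-5-methoxyphenyl)tridecan-1-ol F10, and Appel bromination (CBr4, PPh3, CH2Cl2) would give 6.

## Further compounds

F1 | step 10 | {3-[14-(2-hydroxy-3-isopropoxy-5-methoxyphenyl)tetradecyl]-5-methoxyphenyl}boronic acid | Oc1c(OC(C)C)cc(OC)cc1CCCCCCCCCCCCCCc1cc(B(O)O)cc(OC)c1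
F2 | step 8 | 4-[16-(3-chloro-5-methoxyphenyl)hexadec-1-en-2-yl]-3-isopropoxy-4-(trimethylsilyloxy)cyclobut-2-en-1-one (racemic) | O=C1C=C(OC(C)C)C1(O[Si](C)(C)C)C(=C)CCCCCCCCCCCCCCc1cc(Cl)cc(OC)c1
F3 | step 8 | 3-[14-(3-chloro-5-methoxyphenyl)tetradecyl]-5-isopropoxy-4-(trimethylsilyloxy)phenol | Oc1cc(OC(C)C)c(O[Si](C)(C)C)c(CCCCCCCCCCCCCCc2cc(Cl)cc(OC)c2)c1
F4 | step 9 | 4-[16-(3-chloro-5-methoxyphenyl)hexadec-1-en-2-yl]-3-isopropoxy-4-(methoxymethoxy)cyclobut-2-en-1-one (racemic) | O=C1C=C(OC(C)C)C1(OCOC)C(=C)CCCCCCCCCCCCCCc1cc(Cl)cc(OC)c1
F5 | step 9 | 3-[14-(3-chloro-5-methoxyphenyl)tetradecyl]-5-isopropoxy-4-(methoxymethoxy)phenol | Oc1cc(OC(C)C)c(OCOC)c(CCCCCCCCCCCCCCc2cc(Cl)cc(OC)c2)c1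
F6 | step 9 | 1-chloro-3-{14-[3-isopropoxy-5-methoxy-2-(methoxymethoxy)phenyl]tetradecyl}-5-methoxybenzene | COc1cc(OC(C)C)c(OCOC)c(CCCCCCCCCCCCCCc2cc(Cl)cc(OC)c2)c1
F7 | step 7 | [16-(3-chloro-5-methoxyphenyl)hexadec-1-en-2-yl]magnesium bromide | Br[Mg]C(=C)CCCCCCCCCCCCCCc1cc(Cl)cc(OC)c1
F8 | step 2 | (12-hydroxydodecyl)triphenylphosphonium bromide | [Br-].OCCCCCCCCCCCC[P+](c1ccccc1)(c1ccccc1)c1ccccc1
F9 | step 2 | (12Z)-13-(3-chloro-5-methoxyphenyl)tridec-12-en-1-ol | COc1cc(Cl)cc(/C=C\CCCCCCCCCCCO)c1
F10 | step 2 | 13-(3-chloro-5-methoxyphenyl)tridecan-1-ol | COc1cc(Cl)cc(CCCCCCCCCCCCCO)c1
A1 | alternative 1 | tri-O-methyl macrocycle with an (E)-C1'=C2' double bond | COc1cc(OC)c2Oc3cc(OC)cc(c3)CCCCCCCCCCCC/C=C/c2c1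
A2 | alternative 1 | 21-membered benzylic sulfone (SO2 between C1' and C2' of the tri-O-methyl macrocycle) | COc1cc(OC)c2Oc3cc(OC)cc(c3)CCCCCCCCCCCCCS(=O)(=O)Cc2c1
A3 | alternative 2 | methyl 2-(2-acetyl-3,5-dimethoxyphenyl)acetate | COC(=O)Cc1cc(OC)cc(OC)c1C(C)=O
A4 | alternative 3 | 5,5'-(tetradecane-1,14-diyl)bis(7-hydroxy-2,2-dimethyl-4H-benzo[d][1,3]dioxin-4-one) | O=C1OC(C)(C)Oc2cc(O)cc(CCCCCCCCCCCCCCc3cc(O)cc4OC(C)(C)OC(=O)c34)c12
A5 | alternative 3 | 6,6'-(2,4,19,21-tetraoxodocosane-1,22-diyl)bis(2,2-dimethyl-4H-1,3-dioxin-4-one) | CC1(C)OC(=O)C=C(CC(=O)CC(=O)CCCCCCCCCCCCCCC(=O)CC(=O)CC2=CC(=O)OC(C)(C)O2)O1
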